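The cyclohexane ring is opened retrosynthetically at C8–C9. The feature used is quaternary C10, which bears a methyl, the C1=C2 vinyl group and ring carbon C9: drawing C9 as part of a second vinyl group makes C10 non-stereogenic. One ring-closing metathesis with a chiral molybdenum alkylidene then picks one of the two diastereotopic vinyl groups, closes the six-membered carbocycle, installs the C8=C9 alkene needed for the trans C8/C9 oxygens and fixes C10. The precursor is an acyclic triene whose C5–C7 stereotriad comes from an auxiliary aldol and a cuprate addition, with C6 silylated, a tert-butyl acetate arm on C7 and C4 as a silylated carbinol.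

Key step: step 13

Remark: elemane numbering (C1–C15) is used for all intermediates and β is the ring face of the C10 methyl group; the target SMILES is read as the C9 (R)-2-methylbutanoate and the C6 (Z)-2-methylbut-2-enoate (angelate); the (S)-biphenolate antipode of the molybdenum catalyst is assumed to be the matched one (its mirror image is used otherwise); the temporary C4 carbinol centre (Felkin–Anh epimer drawn) is erased in step 16. PMB = 4-methoxybenzyl, TBS = tert-butyldimethylsilyl, TES = triethylsilyl.

Step 1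
Reactants: 1 (E)-3-methylpent-2-en-4-yn-1-ol; 2 triethyl orthoacetate
Product: 4 ethyl 3-ethynyl-3-methylpent-4-enoate (racemic), via ketene acetal 3 (not isolated)
Conditions: 2 (excess), EtCO2H (cat.), 140 °C, EtOH distilled off
Reagents that add atoms: none
Why: Johnson–Claisen rearrangement, in which acid-catalysed exchange gives ketene acetal 3 and its chair [3,3] shift turns the trisubstituted alkene carbon into the quaternary carbon (future C10) carrying methyl, vinyl and ethynyl; this centre is racemic and becomes non-stereogenic in step 2.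

Step 2
Reactants: 4 ethyl 3-ethynyl-3-methylpent-4-enoate
Product: 5 ethyl 3-ethenyl-3-methylpent-4-enoate
Conditions: H2 (1 atm), Pd/CaCO3 poisoned with Pb(OAc)2, quinoline, hexane, rt, stopped after one equivalent
Reagents that add atoms: none
Why: Lindlar-type cis semi-hydrogenation, since the poisoned palladium surface should reduce the terminal alkyne much faster than the monosubstituted alkene and leave the achiral divinyl ester.

Step 3
Reactants: 5 ethyl 3-ethenyl-3-methylpent-4-enoate
Product: 6 3-ethenyl-3-methylpent-4-enoic acid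
Conditions: LiOH, THF/MeOH/H2O, rt; then 1 M HCl
Reagents that add atoms: lithium hydroxide, [Li+].[OH-]
Why: ester saponification (acyl substitution by hydroxide) at an unhindered CH2CO2Et group, with no stereocentre involved.

Step 4
Reactants: 6 3-ethenyl-3-methylpent-4-enoic acid; 7 (S)-4-benzyl-1,3-thiazolidine-2-thione
Product: 8 (S)-4-benzyl-3-(3-ethenyl-3-methylpent-4-enoyl)-1,3-thiazolidine-2-thione
Conditions: DCC, DMAP (cat.), CH2Cl2, 0 °C to rt
Reagents that add atoms: none
Why: carbodiimide/DMAP N-acylation (Steglich-type) of the acidic thiazolidinethione N–H by an acid that is unbranched at its α-carbon.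

Step 5
Reactants: 9 tert-butyl (triphenyl-λ5-phosphanylidene)acetate; 10 2,2-dimethoxyacetaldehyde
Product: 11 tert-butyl (E)-4,4-dimethoxybut-2-enoate
Conditions: CH2Cl2, rt
Reagents that add atoms: none
Why: Wittig olefination with a stabilised ylide, which should give the E-enoate and leave the acetal untouched.

Step 6
Reactants: 11 tert-butyl (E)-4,4-dimethoxybut-2-enoate
Product: 12 tert-butyl (E)-4-oxobut-2-enoate
Conditions: TsOH·H2O (cat.), acetone/H2O, rt
Reagents that add atoms: water, O
Why: acid-catalysed acetal hydrolysis under conditions mild enough to keep the tert-butyl ester.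

Step 7
Reactants: 8 (S)-4-benzyl-3-(3-ethenyl-3-methylpent-4-enoyl)-1,3-thiazolidine-2-thione; 12 tert-butyl (E)-4-oxobut-2-enoate
Product: 13 tert-butyl (2E,4R,5S)-5-{[(S)-4-benzyl-2-thioxo-1,3-thiazolidin-3-yl]carbonyl}-6-ethenyl-4-hydroxy-6-methylocta-2,7-dienoate (syn aldol; chain C4 and C5 are C6 and C5 of the target)
Conditions: TiCl4, iPr2NEt, N-methylpyrrolidinone, CH2Cl2, 0 °C; then 12, −78 to −40 °C
Reagents that add atoms: none
Why: titanium-mediated Evans-type syn aldol of an N-acyl thiazolidinethione, in which soft enolisation gives the Z-enolate and a chair transition state with the benzyl group shielding one face adds 1,2 to the reactive, non-enolisable aldehyde, setting C5 and C6 syn in the absolute sense dictated by the (S)-auxiliary.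

Step 8
Reactants: 13 syn aldol adduct
Product: 14 tert-butyldimethylsilyl ether of 13 at the C6 hydroxyl
Conditions: TBSOTf, 2,6-lutidine, CH2Cl2, −78 to 0 °C
Reagents that add atoms: tert-butyldimethylsilyl trifluoromethanesulfonate, CC(C)(C)[Si](C)(C)OS(=O)(=O)C(F)(F)F
Why: silyl triflate silylation of a hindered secondary alcohol, which blocks retro-aldol cleavage and protects C6 through the later base and metathesis steps.

Step 9
Reactants: 14 silyl ether of the aldol adduct
Product: 15 tert-butyl (2E)-4-[(tert-butyldimethylsilyl)oxy]-6-ethenyl-5-formyl-6-methylocta-2,7-dienoate (C5 and C6 as in 13)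
Conditions: iBu2AlH, CH2Cl2, −78 °C, added until the yellow colour fades; aq. KNaC4H4O6
Reagents that add atoms: none
Why: partial reduction of the activated N-acyl thiazolidinethione to the aldehyde through a tetrahedral aluminate that is stable at −78 °C, a reaction that should be much faster than attack on the tert-butyl enoate and leaves C5 untouched.

Step 10
Reactants: 16 4-methoxybenzyl alcohol; 17 tributyl(iodomethyl)stannane
Product: 18 tributyl{[(4-methoxybenzyl)oxy]methyl}stannane
Conditions: NaH, THF/DMF, 0 °C to rt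
Reagents that add atoms: none
Why: Williamson ether synthesis by SN2 displacement of the primary iodide with the sodium alkoxide.

Step 11
Reactants: 15 aldehyde; 18 tributyl{[(4-methoxybenzyl)oxy]methyl}stannane
Product: 20 tert-butyl (E)-enoate with C4–OTES (4S) and C3–OPMB and C6–OTBS, via lithium alkoxide 19 (not isolated)
Conditions: 18, n-BuLi, THF, −78 °C; then 15, −78 °C; then Et3SiOTf, −78 to 0 °C
Reagents that add atoms: triethylsilyl trifluoromethanesulfonate, CC[Si](CC)(CC)OS(=O)(=O)C(F)(F)F
Why: tin–lithium exchange gives the α-alkoxymethyllithium, whose 1,2-addition to the aldehyde (faster than attack on the tert-butyl enoate at −78 °C) follows the Felkin–Anh model with the quaternary C10 group anti to the nucleophile, and alkoxide 19 is silylated in the flask; the C4 centre is temporary.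

Step 12
Reactants: 20 bis-silylated enoate
Product: 22 triene tert-butyl ester (4S,5S,6R,7S) with C10 bearing methyl and two vinyl groups (precursor of the key step), via silyl ketene acetal 21 (not isolated)
Conditions: CH2=CHMgBr, CuBr·SMe2 (10 mol %), Me3SiCl, THF, −78 to −40 °C; then aq. NH4Cl
Reagents that add atoms: vinylmagnesium bromide, C=C[Mg]Br
Why: copper-catalysed, Me3SiCl-accelerated conjugate addition to a γ-silyloxy E-enoate, in which the C6 oxygen lies inside and the bulky C5 branch is anti to the incoming copper reagent (modified Felkin–Anh model), so that C7 is set with the vinyl group anti to the C6 oxygen, and work-up hydrolyses ketene acetal 21.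

Step 13
Reactants: 22 triene tert-butyl ester
Product: 23 tert-butyl [10α-ethenyl-10β-methyl-6β-(TBS-oxy)-5β-{2-(PMB-oxy)-1-(TES-oxy)ethyl}cyclohex-8-en-7α-yl]acetate (4S,5S,6R,7S,10R)
Conditions: Mo(N-2,6-iPr2C6H3)(CHCMe2Ph)[(S)-3,3'-di-tert-butyl-5,5',6,6'-tetramethylbiphenyl-2,2'-diolate] (5–10 mol %), C6H6, 0.01 M, 22–50 °C, N2 sweep
Reagents that add atoms: none
Why: The alkylidene exchanges onto the least hindered C8 vinyl group, a molybdacyclobutane forms with one of the two C10 vinyl groups and cycloreverts with loss of ethene; this is ring-closing olefin metathesis, and the closest known reaction type is the catalyst-controlled desymmetrising ring closure of trienes that sets all-carbon quaternary centres. The six-membered ring C5–C6–C7–C8=C9–C10 closes by C8=C9 bond formation with the new alkene inside the ring, and no other ring size is open because C4 is an sp3 silylated carbinol. C10 is the only new stereocentre and is controlled by the chiral biphenolate pocket, which has to engage the vinyl group that leaves the remaining vinyl trans to the C5 branch; the intrinsic bias of the substrate (C5 branch and C6 silyl ether in a chair-like metallacycle) is expected to be small, so the two catalyst antipodes form a matched and a mismatched pair. The step needs diastereotopic-group selectivity, while chemoselectivity is secured by silylation of both hydroxyls, by the tert-butyl ester, and by the absence of a ketone or a 1,1-disubstituted alkene at C4, either of which the C8 alkylidene would capture to give a cyclopentene. The gem-divinyl quaternary carbon favours closure and removal of ethene makes it irreversible.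

Step 14
Reactants: 23 cyclohexene with C4–OTES
Product: 24 cyclohexene with free C4 hydroxyl (C6–OTBS retained)
Conditions: PPTS (cat.), MeOH/CH2Cl2, 0 °C
Reagents that add atoms: none
Why: selective acid-catalysed methanolysis of the triethylsilyl ether, which is far more labile than the hindered tert-butyldimethylsilyl ether at C6.

Step 15
Reactants: 24 cyclohexenyl C4 alcohol
Product: 25 8β,9β-epoxide of 24
Conditions: VO(acac)2 (10 mol %), t-BuOOH (decane), CH2Cl2, 0 °C to rt
Reagents that add atoms: tert-butyl hydroperoxide, CC(C)(C)OO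
Why: hydroxyl-directed vanadium-catalysed epoxidation, in which the vanadate ester of the C4 hydroxyl (on the β face with the C5 branch and bishomoallylic to C9) delivers the peroxide oxygen to the β face of the cis-disubstituted C8=C9 alkene, anti to the C7 arm, setting C8 and C9; the monosubstituted vinyl group should react far more slowly.

Step 16
Reactants: 25 epoxy alcohol
Product: 26 epoxy ketone (C4=O with C3–OPMB)
Conditions: Dess–Martin periodinane, NaHCO3, CH2Cl2, rt
Reagents that add atoms: none
Why: Dess–Martin oxidation of the secondary alcohol under buffered conditions that should not epimerise C5 or open the epoxide.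

Step 17
Reactants: 26 epoxy ketone
Product: 27 epoxide with the C4=C15 methylene group
Conditions: Ph3PCH3Br, KOtBu, THF, 0 °C to rt
Reagents that add atoms: methyltriphenylphosphonium bromide, C[P+](c1ccccc1)(c1ccccc1)c1ccccc1.[Br-]
Why: Wittig methylenation of an activated α-alkoxy ketone by a non-stabilised ylide, which does not attack the epoxide or the tert-butyl ester at these temperatures.

Step 18
Reactants: 27 methylene epoxide
Product: 28 cis-fused 12,8-lactone with free 9β-hydroxyl
Conditions: camphor-10-sulfonic acid (0.2 equiv), CH2Cl2, 0 °C to rt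
Reagents that add atoms: none
Why: acid-catalysed epoxide-opening lactonisation, in which the ester carbonyl oxygen attacks the protonated epoxide at C8 from the α face in a 5-exo mode with inversion and the tert-butyl group leaves as isobutene, so that C8–O (α) and the C9 hydroxyl (β) follow directly from the epoxide.

Step 19
Reactants: 28 hydroxy lactone
Product: 31 α-methylene lactone with free 9β-hydroxyl, via Mannich base 29 (not isolated), via ammonium iodide 30 (not isolated)
Conditions: LiN(iPr)2 (2.5 equiv), THF, −78 °C; CH2=NMe2+ I−, −78 °C to rt; MeI, MeOH, rt; NaHCO3 (aq), CH2Cl2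
Reagents that add atoms: N,N-dimethylmethyleneiminium iodide, C=[N+](C)C.[I-]
Why: lactone α-methylenation by a Mannich reaction of the dianion (C9 alkoxide and lactone enolate) followed by N-methylation and Hofmann-type β-elimination, carried out before any epimerisable or isomerisable ester is present.

Step 20
Reactants: 31 α-methylene lactone alcohol; 32 (R)-2-methylbutanoic acid
Product: 33 C9 (R)-2-methylbutanoate
Conditions: DCC, DMAP, CH2Cl2, rt
Reagents that add atoms: none
Why: Steglich esterification of the C9 alcohol through the acylpyridinium ion, conditions under which the α-stereocentre of the acid should be preserved.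

Step 21
Reactants: 33 C9 ester with C6–OTBS
Product: 34 C6 alcohol
Conditions: HF·pyridine, pyridine, THF, 0 °C to rt
Reagents that add atoms: none
Why: fluoride-mediated desilylation under mildly acidic conditions that tolerate the α-methylene lactone, the ester and the PMB ether.

Step 22
Reactants: 34 C6 alcohol; 35 angelic acid ((Z)-2-methylbut-2-enoic acid)
Product: 37 C6 angelate with C3–OPMB, via mixed anhydride 36 (not isolated)
Conditions: 35, 2,4,6-Cl3C6H2COCl, Et3N, toluene, rt; then 34, toluene, 80 °C
Reagents that add atoms: none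
Why: Yamaguchi esterification, in which mixed anhydride 36 acylates the hindered C6 alcohol at its less shielded angeloyl carbonyl without DMAP, conditions chosen to keep the Z alkene from isomerising to the tiglate.

Step 23
Reactants: 37 PMB ether
Product: 38 C3 allylic alcohol
Conditions: DDQ, CH2Cl2/pH 7 buffer, 0 °C
Reagents that add atoms: none
Why: oxidative cleavage of the 4-methoxybenzyl ether by DDQ (hydride abstraction and hydrolysis of the oxocarbenium ion), to which esters, lactone and alkenes are inert.

Step 24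
Reactants: 38 allylic alcohol
Product: 39 CNP0295282.1 (target)
Conditions: MnO2, CH2Cl2, rt
Reagents that add atoms: none
Why: chemoselective MnO2 oxidation of the only remaining alcohol, a primary allylic one, to the α-substituted acrolein.

Compound list
1 | (E)-3-methylpent-2-en-4-yn-1-ol | C#C/C(C)=C/CO | starting material
2 | triethyl orthoacetate | CCOC(C)(OCC)OCC | starting material
3 | 1-ethoxy-1-[(E)-3-methylpent-2-en-4-ynyloxy]ethene | C#C/C(C)=C/COC(=C)OCC | intermediate (not isolated)
4 | ethyl 3-ethynyl-3-methylpent-4-enoate (racemic) | CCOC(=O)CC(C)(C=C)C#C | intermediate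
5 | ethyl 3-ethenyl-3-methylpent-4-enoate | CCOC(=O)CC(C)(C=C)C=C | intermediate
6 | 3-ethenyl-3-methylpent-4-enoic acid | OC(=O)CC(C)(C=C)C=C | intermediate
7 | (S)-4-benzyl-1,3-thiazolidine-2-thione | S=C1N[C@@H](Cc2ccccc2)CS1 | starting material
8 | (S)-4-benzyl-3-(3-ethenyl-3-methylpent-4-enoyl)-1,3-thiazolidine-2-thione | C=CC(C)(C=C)CC(=O)N1[C@@H](Cc2ccccc2)CSC1=S | intermediate
9 | tert-butyl (triphenyl-λ5-phosphanylidene)acetate | CC(C)(C)OC(=O)C=P(c1ccccc1)(c1ccccc1)c1ccccc1 | starting material
10 | 2,2-dimethoxyacetaldehyde | COC(OC)C=O | starting material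
11 | tert-butyl (E)-4,4-dimethoxybut-2-enoate | COC(OC)/C=C/C(=O)OC(C)(C)C | intermediate
12 | tert-butyl (E)-4-oxobut-2-enoate | O=C/C=C/C(=O)OC(C)(C)C | intermediate
13 | tert-butyl (2E,4R,5S)-5-{[(S)-4-benzyl-2-thioxo-1,3-thiazolidin-3-yl]carbonyl}-6-ethenyl-4-hydroxy-6-methylocta-2,7-dienoate | C=CC(C)(C=C)[C@H](C(=O)N1[C@@H](Cc2ccccc2)CSC1=S)[C@H](O)/C=C/C(=O)OC(C)(C)C | intermediate
14 | C6 tert-butyldimethylsilyl ether of 13 | C=CC(C)(C=C)[C@H](C(=O)N1[C@@H](Cc2ccccc2)CSC1=S)[C@H](O[Si](C)(C)C(C)(C)C)/C=C/C(=O)OC(C)(C)C | intermediate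
15 | tert-butyl (2E)-4-[(tert-butyldimethylsilyl)oxy]-6-ethenyl-5-formyl-6-methylocta-2,7-dienoate (C5, C6 as in 13) | C=CC(C)(C=C)[C@H](C=O)[C@H](O[Si](C)(C)C(C)(C)C)/C=C/C(=O)OC(C)(C)C | intermediate
16 | 4-methoxybenzyl alcohol | COc1ccc(CO)cc1 | starting material
17 | tributyl(iodomethyl)stannane | CCCC[Sn](CCCC)(CCCC)CI | starting material
18 | tributyl{[(4-methoxybenzyl)oxy]methyl}stannane | CCCC[Sn](CCCC)(CCCC)COCc1ccc(OC)cc1 | intermediate
19 | lithium alkoxide of the C4 carbinol (4S; C3–OPMB, C6–OTBS, E-enoate) | [Li+].C=CC(C)(C=C)[C@H]([C@H]([O-])COCc1ccc(OC)cc1)[C@H](O[Si](C)(C)C(C)(C)C)/C=C/C(=O)OC(C)(C)C | intermediate (not isolated)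
20 | tert-butyl (E)-enoate with C4–OTES (4S), C3–OPMB, C6–OTBS (C5, C6 as in 13) | C=CC(C)(C=C)[C@H]([C@H](O[Si](CC)(CC)CC)COCc1ccc(OC)cc1)[C@H](O[Si](C)(C)C(C)(C)C)/C=C/C(=O)OC(C)(C)C | intermediate
21 | tert-butyl trimethylsilyl ketene acetal of 22 | C=CC(C)(C=C)[C@H]([C@H](O[Si](CC)(CC)CC)COCc1ccc(OC)cc1)[C@H](O[Si](C)(C)C(C)(C)C)[C@@H](C=C(O[Si](C)(C)C)OC(C)(C)C)C=C | intermediate (not isolated)
22 | tert-butyl 3,6-diethenyl-4-(TBS-oxy)-5-[2-(PMB-oxy)-1-(TES-oxy)ethyl]-6-methyloct-7-enoate; elemane numbering (4S,5S,6R,7S) | C=CC(C)(C=C)[C@H]([C@H](O[Si](CC)(CC)CC)COCc1ccc(OC)cc1)[C@H](O[Si](C)(C)C(C)(C)C)[C@@H](CC(=O)OC(C)(C)C)C=C | intermediate (key-step precursor)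
23 | tert-butyl [10α-ethenyl-10β-methyl-6β-(TBS-oxy)-5β-{2-(PMB-oxy)-1-(TES-oxy)ethyl}cyclohex-8-en-7α-yl]acetate; (4S,5S,6R,7S,10R) | C=C[C@@]1(C)[C@H]([C@H](O[Si](CC)(CC)CC)COCc2ccc(OC)cc2)[C@H](O[Si](C)(C)C(C)(C)C)[C@@H](CC(=O)OC(C)(C)C)C=C1 | intermediate (key-step product)
24 | C4 alcohol from 23 (C6–OTBS) | C=C[C@@]1(C)[C@H]([C@H](O)COCc2ccc(OC)cc2)[C@H](O[Si](C)(C)C(C)(C)C)[C@@H](CC(=O)OC(C)(C)C)C=C1 | intermediate
25 | 8β,9β-epoxide of 24 | C=C[C@@]1(C)[C@H]([C@H](O)COCc2ccc(OC)cc2)[C@H](O[Si](C)(C)C(C)(C)C)[C@@H](CC(=O)OC(C)(C)C)[C@@H]3O[C@H]13 | intermediate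
26 | 8β,9β-epoxy C4 ketone | C=C[C@@]1(C)[C@H](C(=O)COCc2ccc(OC)cc2)[C@H](O[Si](C)(C)C(C)(C)C)[C@@H](CC(=O)OC(C)(C)C)[C@@H]3O[C@H]13 | intermediate
27 | 8β,9β-epoxide with C4=C15 methylene | C=C[C@@]1(C)[C@H](C(=C)COCc2ccc(OC)cc2)[C@H](O[Si](C)(C)C(C)(C)C)[C@@H](CC(=O)OC(C)(C)C)[C@@H]3O[C@H]13 | intermediate
28 | 9β-hydroxy-6β-(TBS-oxy)-3-(PMB-oxy)elema-1,4(15)-dien-12,8α-olide | C=C[C@@]1(C)[C@H](C(=C)COCc2ccc(OC)cc2)[C@H](O[Si](C)(C)C(C)(C)C)[C@H]3CC(=O)O[C@H]3[C@@H]1O | intermediate
29 | 11-(dimethylaminomethyl) derivative of 28 (C11 epimers) | C=C[C@@]1(C)[C@H](C(=C)COCc2ccc(OC)cc2)[C@H](O[Si](C)(C)C(C)(C)C)[C@H]3C(CN(C)C)C(=O)O[C@H]3[C@@H]1O | intermediate (not isolated)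
30 | trimethylammonium iodide from 29 | [I-].C=C[C@@]1(C)[C@H](C(=C)COCc2ccc(OC)cc2)[C@H](O[Si](C)(C)C(C)(C)C)[C@H]3C(C[N+](C)(C)C)C(=O)O[C@H]3[C@@H]1O | intermediate (not isolated)
31 | 9β-hydroxy-6β-(TBS-oxy)-3-(PMB-oxy)elema-1,4(15),11(13)-trien-12,8α-olide | C=C[C@@]1(C)[C@H](C(=C)COCc2ccc(OC)cc2)[C@H](O[Si](C)(C)C(C)(C)C)[C@H]3C(=C)C(=O)O[C@H]3[C@@H]1O | intermediate
32 | (R)-2-methylbutanoic acid | CC[C@@H](C)C(=O)O | starting material
33 | 9β-[(R)-2-methylbutanoyloxy] derivative of 31 | C=C[C@@]1(C)[C@H](C(=C)COCc2ccc(OC)cc2)[C@H](O[Si](C)(C)C(C)(C)C)[C@H]3C(=C)C(=O)O[C@H]3[C@@H]1OC(=O)[C@H](C)CC | intermediate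
34 | 6β-alcohol from 33 | C=C[C@@]1(C)[C@H](C(=C)COCc2ccc(OC)cc2)[C@H](O)[C@H]3C(=C)C(=O)O[C@H]3[C@@H]1OC(=O)[C@H](C)CC | intermediate
35 | angelic acid, (Z)-2-methylbut-2-enoic acid | C/C=C(/C)C(=O)O | starting material
36 | (Z)-2-methylbut-2-enoic 2,4,6-trichlorobenzoic anhydride | C/C=C(/C)C(=O)OC(=O)c1c(Cl)cc(Cl)cc1Cl | intermediate (not isolated)
37 | 6β-angeloyloxy-9β-[(R)-2-methylbutanoyloxy]-3-(PMB-oxy)elema-1,4(15),11(13)-trien-12,8α-olide | C=C[C@@]1(C)[C@H](C(=C)COCc2ccc(OC)cc2)[C@H](OC(=O)/C(C)=C\C)[C@H]3C(=C)C(=O)O[C@H]3[C@@H]1OC(=O)[C@H](C)CC | intermediate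
38 | 3-hydroxy analogue of the target (C3 allylic alcohol) | C=C[C@@]1(C)[C@H](C(=C)CO)[C@H](OC(=O)/C(C)=C\C)[C@H]2C(=C)C(=O)O[C@H]2[C@@H]1OC(=O)[C@H](C)CC | intermediate
39 | CNP0295282.1: (5R,6S,7R,8R,9R,10S)-6-[(Z)-2-methylbut-2-enoyloxy]-9-[(R)-2-methylbutanoyloxy]-3-oxoelema-1,4(15),11(13)-trien-12,8-olide | C=C[C@@]1(C)[C@H](C(=C)C=O)[C@H](OC(=O)/C(C)=C\C)[C@H]2C(=C)C(=O)O[C@H]2[C@@H]1OC(=O)[C@H](C)CC | target

Total step count: 24. Longest linear sequence: 21 steps (1–4, 7–9, 11–24); steps 5–6 and step 10 are side branches.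

Steps most likely to fail

Step 13. The alkylidene may close onto either diastereotopic vinyl group without useful preference, or prefer the wrong one with both catalyst antipodes, which scrambles C10. Fallback (sets out from 22, comes back at 24): the choice between the vinyl groups is moved to a separable and recyclable pre-differentiation. Acidic methanolysis of the triethylsilyl ether of 22 (PPTS, MeOH) gives triene alcohol F1. A 5-exo iodoetherification from the C4 hydroxyl (I2, NaHCO3, MeCN, 0 °C) ties one C10 vinyl group up as 2-(iodomethyl)tetrahydrofuran F2. The diastereomer whose free vinyl group is trans to the C6 chain across C5–C10 is separated, and the others are returned to F1 with Zn in EtOH. Ring closure of F2 with RuCl2(PCy3)(H2IMes)(=CHPh) then needs no group selection and should give trans-fused bicyclic iodoether F3. Zn/AcOH reductive opening of the β-iodo ether regenerates the C1=C2 vinyl group and the C4 hydroxyl, which is 24.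

Step 15. Oxygen transfer may be slow, or may go to the C10 vinyl group, because the directing hydroxyl is one carbon further from the ring alkene than in the usual homoallylic case. Fallback (sets out from 24, comes back at 26): the better-precedented homoallylic C6 hydroxyl is used as the director. Dess–Martin oxidation of 24 gives ketone F4, and HF·pyridine frees the C6 hydroxyl to give hydroxy ketone F5. Its β-oriented hydroxyl directs VO(acac)2/t-BuOOH epoxidation to the β face of C8=C9 to give epoxy alcohol F6. TBSOTf/2,6-lutidine at −78 °C then returns 26.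

Step 22. Acylation of the hindered C6 hydroxyl may stall, and forcing it risks isomerisation of the angelate to the tiglate. Fallback (sets out from 34, comes back at 37): the Z alkene is built on the ester. Steglich esterification of 34 with 2-[bis(2,2,2-trifluoroethoxy)phosphoryl]propanoic acid (DCC, DMAP) gives phosphonate ester F7. Still–Gennari olefination with acetaldehyde (KN(SiMe3)2, 18-crown-6, THF, −78 °C) should then deliver the (Z)-2-methylbut-2-enoate 37.

Further compounds
F1 | step 13 | triene C4 alcohol (22 without the triethylsilyl group) | C=CC(C)(C=C)[C@H]([C@H](O)COCc1ccc(OC)cc1)[C@H](O[Si](C)(C)C(C)(C)C)[C@@H](CC(=O)OC(C)(C)C)C=C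
F2 | step 13 | 2-(iodomethyl)tetrahydrofuran from C4–O and one C10 vinyl group (iodomethyl-bearing carbon: either epimer) | ICC1O[C@H](COCc2ccc(OC)cc2)[C@H]([C@H](O[Si](C)(C)C(C)(C)C)[C@@H](CC(=O)OC(C)(C)C)C=C)[C@@]1(C)C=C
F3 | step 13 | trans-fused bicyclic iodoether (cyclohexene fused to the tetrahydrofuran at C5–C10) | ICC1O[C@H](COCc2ccc(OC)cc2)[C@@H]3[C@H](O[Si](C)(C)C(C)(C)C)[C@@H](CC(=O)OC(C)(C)C)C=C[C@@]13C
F4 | step 15 | cyclohexenyl C4 ketone (C6–OTBS) | C=C[C@@]1(C)[C@H](C(=O)COCc2ccc(OC)cc2)[C@H](O[Si](C)(C)C(C)(C)C)[C@@H](CC(=O)OC(C)(C)C)C=C1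
F5 | step 15 | cyclohexenyl C4 ketone with free 6β-hydroxyl | C=C[C@@]1(C)[C@H](C(=O)COCc2ccc(OC)cc2)[C@H](O)[C@@H](CC(=O)OC(C)(C)C)C=C1
F6 | step 15 | 8β,9β-epoxy C4 ketone with free 6β-hydroxyl | C=C[C@@]1(C)[C@H](C(=O)COCc2ccc(OC)cc2)[C@H](O)[C@@H](CC(=O)OC(C)(C)C)[C@@H]3O[C@H]13
F7 | step 22 | C6 2-[bis(2,2,2-trifluoroethoxy)phosphoryl]propanoate of 34 (phosphonate α-carbon: both epimers) | C=C[C@@]1(C)[C@H](C(=C)COCc2ccc(OC)cc2)[C@H](OC(=O)C(C)P(=O)(OCC(F)(F)F)OCC(F)(F)F)[C@H]3C(=C)C(=O)O[C@H]3[C@@H]1OC(=O)[C@H](C)CC
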